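Xanthanolide numbering is used: C1–C15 for the hydroxy-enone half, C1′–C15′ for the epoxide half; ring C is the cyclohexene C1–C2–C3–C11′–C13′–C5.
Retrosynthesis: cut C2′=C3′ (cross-metathesis with methyl vinyl ketone), unmask C11=C13 from a selenide, then open ring C at C1–C2, C3–C11′ and C5–C13′ into three pieces: a C1 ketone with a C5 enolate, the α-methylidene lactone C11′=C13′ of the epoxide half, and (E)-4-nitrobut-3-en-2-one as C2–C3–C4–C15.
Enabling feature: C1 (tertiary carbinol, a latent ketone carbon) and C11′ (lactone α-carbon, a latent enolate) sit 1,4 to each other across C5–C13′ and are bridged by the enone C2=C3–C4=O; a nitro group on C2 makes C3 the electrophile, then C2 the nucleophile, then leaves as nitrite.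
Forward order: one enyne lactone 19 serves both halves; enyne metathesis and epoxidation give the epoxide half 21, alkyne hydration and enol-ether metathesis give cycloheptanone 25; the lactone rings arise first, then the seven-membered rings, then ring C, last the enone side chain.
Stereochemistry: C10/C10′ from (S)-but-3-yn-2-ol (SN2 inversion), C7/C8 from the (S)-benzyloxazolidinone syn-aldol, the epoxide and C5, C1, C11′ by substrate control (β face of the cycloheptene and of the ketone enolate, convex face of the cis-fused lactone enolate, trans ring closure).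

Key step: step 21

Remark: 26 is drawn as the C11 epimer expected from convex-face protonation; either epimer gives the same methylidene lactone in step 22.

Step 1
Reactants: 1 (2S)-but-3-yn-2-ol
Product: 2 (2S)-but-3-yn-2-yl 4-methylbenzenesulfonate
Conditions: TsCl, Et3N, DMAP (cat.), CH2Cl2, 0 °C
Reagents that add atoms: 4-toluenesulfonyl chloride, Cc1ccc(cc1)S(Cl)(=O)=O
Why: O-sulfonylation (tosylation) leaves the C–O bond untouched, so the (S) configuration is kept and the carbinol becomes a leaving group.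

Step 2
Reactants: 2 (2S)-but-3-yn-2-yl 4-methylbenzenesulfonate; 3 dimethyl malonate
Product: 5 dimethyl 2-[(2S)-but-3-yn-2-yl]propanedioate, via sodium dimethyl malonate 4 (not isolated)
Conditions: NaH, THF/DMF, 0 °C; then 2, 50 °C
Reagents that add atoms: none
Why: Malonic ester alkylation by SN2 displacement of the secondary propargylic tosylate should proceed with inversion (the soft malonate favours direct substitution over SN2′), which sets the future C10 methyl stereocentre.

Step 3
Reactants: 5 dimethyl 2-[(2S)-but-3-yn-2-yl]propanedioate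
Product: 6 methyl (3S)-3-methylpent-4-ynoate
Conditions: LiCl, H2O, DMSO, 150 °C
Reagents that add atoms: none
Why: Krapcho dealkoxycarbonylation removes one ester under neutral conditions that touch neither the terminal alkyne nor the stereocentre.

Step 4
Reactants: 6 methyl (3S)-3-methylpent-4-ynoate
Product: 7 (3S)-3-methylpent-4-ynal
Conditions: i-Bu2AlH (1.05 equiv), CH2Cl2, −78 °C
Reagents that add atoms: none
Why: Partial ester reduction stops at the tetrahedral aluminate at low temperature and releases the aldehyde on work-up, the stereocentre being β to the carbonyl and not epimerisable.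

Step 5
Reactants: 8 (4S)-4-benzyl-1,3-oxazolidin-2-one; 9 pent-4-enoyl chloride
Product: 10 (4S)-4-benzyl-3-(pent-4-enoyl)-1,3-oxazolidin-2-one
Conditions: Et3N, DMAP (cat.), CH2Cl2, 0 °C → rt
Reagents that add atoms: none
Why: DMAP-catalysed N-acylation of the oxazolidinone with the acid chloride gives the Evans imide.

Step 6
Reactants: 10 (4S)-4-benzyl-3-(pent-4-enoyl)-1,3-oxazolidin-2-one; 7 (3S)-3-methylpent-4-ynal
Product: 12 (4S)-4-benzyl-3-[(2S,3R,5S)-3-hydroxy-5-methyl-2-(prop-2-en-1-yl)hept-6-ynoyl]-1,3-oxazolidin-2-one, via dibutylboron enolate 11 (not isolated)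
Conditions: Bu2BOTf, i-Pr2NEt, CH2Cl2, 0 °C; then 7, −78 → 0 °C; then pH 7 buffer, MeOH, H2O2
Reagents that add atoms: none
Why: Evans syn-aldol reaction: the (Z)-boron enolate reacts through a Zimmerman–Traxler chair on the face opposite the benzyl group, which sets C7 and C8 syn with the absolute configuration fixed by the (S)-auxiliary and independent of the remote C10 centre.

Step 7
Reactants: 12 aldol imide
Product: 13 (2S,3R,5S)-3-hydroxy-N-methoxy-N,5-dimethyl-2-(prop-2-en-1-yl)hept-6-ynamide
Conditions: MeONHMe·HCl, AlMe3, CH2Cl2, −20 → 0 °C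
Reagents that add atoms: N,O-dimethylhydroxylamine hydrochloride, CNOC.Cl
Why: Aluminium amide transamidation (Weinreb amide formation) is directed by the free β-hydroxyl group and releases the auxiliary without epimerisation.

Step 8
Reactants: 13 hydroxy Weinreb amide
Product: 14 (2S,3R,5S)-N-methoxy-N,5-dimethyl-2-(prop-2-en-1-yl)-3-[(triethylsilyl)oxy]hept-6-ynamide
Conditions: TESCl, imidazole, CH2Cl2, 0 °C
Reagents that add atoms: chlorotriethylsilane, CC[Si](Cl)(CC)CC
Why: Silylation of the secondary alcohol protects it from the strong bases of the next two steps.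

Step 9
Reactants: 14 silyl ether Weinreb amide
Product: 15 (3S,4R,6S)-6-methyl-3-(prop-2-en-1-yl)-4-[(triethylsilyl)oxy]oct-7-yn-2-one
Conditions: MeMgBr (3 equiv), THF, −20 → 0 °C
Reagents that add atoms: methylmagnesium bromide, C[Mg]Br
Why: Weinreb ketone synthesis: the chelated tetrahedral intermediate prevents over-addition, and the excess Grignard reagent only deprotonates the terminal alkyne reversibly.

Step 10
Reactants: 15 methyl ketone
Product: 17 (3S,4R,6S)-6-methyl-3-(prop-2-en-1-yl)-4-[(triethylsilyl)oxy]oct-1-en-7-yn-2-yl trifluoromethanesulfonate, via potassium enolate 16 (not isolated)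
Conditions: KN(SiMe3)2, THF, −78 °C; then PhNTf2, −78 → 0 °C
Reagents that add atoms: N-phenylbis(trifluoromethanesulfonimide), FC(F)(F)S(=O)(=O)N(c1ccccc1)S(=O)(=O)C(F)(F)F
Why: Kinetic deprotonation at the methyl group by the bulky amide and O-triflation of the enolate (enol triflate formation) give the 2-triflyloxy-1-alkene without touching the C7 methine.

Step 11
Reactants: 17 silyl ether vinyl triflate
Product: 18 (3S,4R,6S)-4-hydroxy-6-methyl-3-(prop-2-en-1-yl)oct-1-en-7-yn-2-yl trifluoromethanesulfonate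
Conditions: HF·pyridine, pyridine, THF, 0 °C
Reagents that add atoms: none
Why: Fluoride-mediated desilylation frees the C8 hydroxyl, and the vinyl triflate is stable to buffered HF·pyridine.

Step 12
Reactants: 18 hydroxy vinyl triflate
Product: 19 (4R,5R)-3-methylidene-5-[(2S)-2-methylbut-3-yn-1-yl]-4-(prop-2-en-1-yl)oxolan-2-one
Conditions: Pd(PPh3)4 (5 mol%), CO (1 atm), n-Bu3N, MeCN, 65 °C
Reagents that add atoms: carbon monoxide, [C-]#[O+]
Why: Palladium-catalysed carbonylative lactonisation (oxidative addition of the vinyl triflate, CO insertion, capture of the acylpalladium by the C8 hydroxyl) gives the α-methylidene-γ-butyrolactone, whose cis C7/C8 relationship follows from the syn-aldol.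

Step 13
Reactants: 19 enyne lactone
Product: 20 (3aR,7S,8aR)-6-ethenyl-7-methyl-3-methylidene-3,3a,4,7,8,8a-hexahydro-2H-cyclohepta[b]furan-2-one
Conditions: second-generation Grubbs catalyst (5 mol%), ethylene (1 atm), CH2Cl2, 40 °C
Reagents that add atoms: none
Why: Ring-closing enyne metathesis (exo mode) joins the allyl terminus to the alkyne to give the 1-vinylcycloheptene, the electron-poor 1,1-disubstituted lactone alkene taking no part.

Step 14
Reactants: 20 vinyl diene lactone
Product: 21 1β,5β-epoxide of 20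
Conditions: mCPBA, NaHCO3, CH2Cl2, 0 °C
Reagents that add atoms: 3-chloroperoxybenzoic acid, OOC(=O)c1cccc(Cl)c1
Why: Prilezhaev epoxidation should take the most electron-rich, trisubstituted C1=C5 bond of the diene on its β face (syn to the pseudo-equatorial C10 methyl, anti to the pseudo-axial H-7 and H-10 of the lactone-bridged cycloheptene), which sets C1′ and C5′.

Step 15
Reactants: 19 enyne lactone
Product: 22 (4R,5R)-3-methylidene-5-[(2S)-2-methyl-3-oxobutyl]-4-(prop-2-en-1-yl)oxolan-2-one
Conditions: Ph3PAuNTf2 (2 mol%), H2O, 1,4-dioxane, 60 °C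
Reagents that add atoms: water, O
Why: Gold-catalysed Markovnikov hydration of the terminal alkyne gives the methyl ketone under neutral conditions that spare the methylidene lactone and the adjacent C10 centre.

Step 16
Reactants: 22 methyl ketone lactone
Product: 23 (4R,5R)-5-[(2S)-3-[(tert-butyldimethylsilyl)oxy]-2-methylbut-3-en-1-yl]-3-methylidene-4-(prop-2-en-1-yl)oxolan-2-one
Conditions: TBSOTf, Et3N, CH2Cl2, −78 → 0 °C
Reagents that add atoms: tert-butyldimethylsilyl trifluoromethanesulfonate, CC(C)(C)[Si](C)(C)OS(=O)(=O)C(F)(F)F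
Why: Soft enolisation (silyl enol ether formation) removes a proton from the unhindered methyl group, not from the C10 methine, and gives the 2-silyloxy-1-alkene.

Step 17
Reactants: 23 acyclic silyl enol ether
Product: 25 (3aR,7S,8aR)-7-methyl-3-methylidenehexahydro-2H-cyclohepta[b]furan-2,6(3H)-dione, via cyclic silyl enol ether 24 (not isolated)
Conditions: second-generation Grubbs catalyst (10 mol%), toluene, 80 °C; then 1 M HCl, THF, rt
Reagents that add atoms: none
Why: Ring-closing metathesis of the silyl enol ether with the allyl group closes the seven-membered ring as the C1=C5 enol silane, and acid hydrolysis then gives the cycloheptanone with its carbonyl at C1.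

Step 18
Reactants: 25 keto methylidene lactone
Product: 26 (3S,3aR,7S,8aR)-7-methyl-3-[(phenylselanyl)methyl]hexahydro-2H-cyclohepta[b]furan-2,6(3H)-dione
Conditions: PhSeH, Et3N (cat.), THF, 0 °C
Reagents that add atoms: benzeneselenol, [SeH]c1ccccc1
Why: Conjugate addition of the selenol masks this half's methylidene lactone so that it cannot act as an acceptor in step 21; convex-face protonation sets C11, which is destroyed again in step 22.

Step 19
Reactants: 27 2-oxopropanal (40% in water); 28 nitromethane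
Product: 29 3-hydroxy-4-nitrobutan-2-one (racemic)
Conditions: NaHCO3 (cat.), H2O/THF, 0 °C → rt
Reagents that add atoms: none
Why: The Henry (nitro-aldol) reaction takes the aldehyde carbonyl, which is far more electrophilic than the ketone.

Step 20
Reactants: 29 3-hydroxy-4-nitrobutan-2-one
Product: 31 (3E)-4-nitrobut-3-en-2-one, via nitro mesylate 30 (not isolated)
Conditions: MsCl, Et3N (2 equiv), CH2Cl2, −20 °C; used at once
Reagents that add atoms: none
Why: Mesylation and base-induced β-elimination (E1cB through the nitronate) dehydrate the nitro-aldol to the (E)-nitro enone.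

Step 21
Reactants: 26 selenide ketone; 21 vinyl epoxide lactone; 31 (3E)-4-nitrobut-3-en-2-one
Product: 36 13-(phenylselanyl)-11,13-dihydro derivative of 38, via lithium cycloheptenolate 32 (not isolated), via lithium lactone enolate 33 (not isolated), via lithium nitronate 34 (not isolated), via lithium nitro alkoxide 35 (not isolated)
Conditions: lithium 2,2,6,6-tetramethylpiperidide (1.0 equiv), THF, −78 °C; then 21, −78 °C; then 31, −78 → 0 °C; then DBU (0.2 equiv), rt
Reagents that add atoms: none
Why: Proposed new method: the kinetic C1/C5 lithium enolate of 26 adds to the methylidene lactone of 21 (C5–C13′), the lactone enolate so formed adds to the nitro enone at the carbon β to nitro (C3–C11′), the nitronate closes onto the C1 ketone in a nitro-aldol (C1–C2), and E1cB loss of nitrite from the β-nitro ketone leaves the C2=C3 enone, so that the nitro enone serves as a 1,2-ambiphilic equivalent of but-3-yn-2-one; the closest known reaction types are Michael–Michael–ring-closure cascades of ketone enolates with two acrylates, Michael–Henry annulations of nitroalkenes onto tethered ketones, and addition–HNO2 elimination on β-nitro enones. Ring C is the only ring closed, by 6-exo-trig attack of the nitronate carbon C2 on the C1 carbonyl. C5 is set by attack on the β face of the cycloheptanone enolate (cis to the C10 methyl, which is also the thermodynamic cis-2,7-disubstituted ketone), C11′ by approach of the nitro enone to the convex face of the cis-fused lactone enolate (anti to C6′), and C1 by chair-like closure on the α face of the carbonyl to the trans-fused ring with the hydroxyl β, the reversible nitro-aldol being drained by the irreversible nitrite loss; C2 and C3 end as sp2 centres. The step needs enolisation at the C5 methylene and not at the C10 methine (bulky amide, kinetic conditions), a single Michael acceptor in the first addition (the lactone of 26 is masked as the selenide), attack α to the acetyl group (the nitro group dominates the polarisation of 31), and ring closure before nitrite loss (under aprotic conditions the only anion before closure is the nitronate, which cannot eliminate).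

Step 22
Reactants: 36 selenide
Product: 38 4′,15′-dinor target (C1′ vinyl in place of the 3-oxobutenyl chain), via selenoxide 37 (not isolated)
Conditions: NaIO4, NaHCO3, THF/H2O, 0 °C → rt
Reagents that add atoms: none
Why: Oxidation to the selenoxide and syn-elimination (selenoxide elimination) towards the only β-hydrogen, H-11, regenerate the C11=C13 methylidene lactone without touching the enone, the vinyl epoxide or the tertiary alcohol.

Step 23
Reactants: 38 vinyl epoxide dimer; 39 but-3-en-2-one
Product: 40 CNP0177598.1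
Conditions: second-generation Hoveyda–Grubbs catalyst (10 mol%), 39 (10 equiv), CH2Cl2, 40 °C
Reagents that add atoms: none
Why: Olefin cross-metathesis of the monosubstituted vinyl group with methyl vinyl ketone should give the (E)-enone, the 1,1-disubstituted methylidene lactone and the trisubstituted ring enone being too hindered and electron-poor to react.

Compound list
1 | (2S)-but-3-yn-2-ol | C[C@H](O)C#C | starting material
2 | (2S)-but-3-yn-2-yl 4-methylbenzenesulfonate | Cc1ccc(cc1)S(=O)(=O)O[C@@H](C)C#C | intermediate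
3 | dimethyl malonate | COC(=O)CC(=O)OC | starting material
4 | sodium dimethyl malonate | [Na+].COC(=O)[CH-]C(=O)OC | intermediate
5 | dimethyl 2-[(2S)-but-3-yn-2-yl]propanedioate | COC(=O)C(C(=O)OC)[C@H](C)C#C | intermediate
6 | methyl (3S)-3-methylpent-4-ynoate | COC(=O)C[C@H](C)C#C | intermediate
7 | (3S)-3-methylpent-4-ynal | O=CC[C@H](C)C#C | intermediate
8 | (4S)-4-benzyl-1,3-oxazolidin-2-one | O=C1N[C@@H](Cc2ccccc2)CO1 | starting material
9 | pent-4-enoyl chloride | C=CCCC(Cl)=O | starting material
10 | (4S)-4-benzyl-3-(pent-4-enoyl)-1,3-oxazolidin-2-one | C=CCCC(=O)N1C(=O)OC[C@@H]1Cc1ccccc1 | intermediate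
11 | (Z)-dibutylboron enolate of 10 | C=CC/C=C(\OB(CCCC)CCCC)N1C(=O)OC[C@@H]1Cc1ccccc1 | intermediate
12 | (4S)-4-benzyl-3-[(2S,3R,5S)-3-hydroxy-5-methyl-2-(prop-2-en-1-yl)hept-6-ynoyl]-1,3-oxazolidin-2-one | O[C@H](C[C@H](C)C#C)[C@@H](C(=O)N1C(=O)OC[C@@H]1Cc1ccccc1)CC=C | intermediate
13 | (2S,3R,5S)-3-hydroxy-N-methoxy-N,5-dimethyl-2-(prop-2-en-1-yl)hept-6-ynamide | O[C@H](C[C@H](C)C#C)[C@@H](C(=O)N(C)OC)CC=C | intermediate
14 | (2S,3R,5S)-N-methoxy-N,5-dimethyl-2-(prop-2-en-1-yl)-3-[(triethylsilyl)oxy]hept-6-ynamide | CC[Si](CC)(CC)O[C@H](C[C@H](C)C#C)[C@@H](C(=O)N(C)OC)CC=C | intermediate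
15 | (3S,4R,6S)-6-methyl-3-(prop-2-en-1-yl)-4-[(triethylsilyl)oxy]oct-7-yn-2-one | CC[Si](CC)(CC)O[C@H](C[C@H](C)C#C)[C@@H](C(C)=O)CC=C | intermediate
16 | potassium enolate of 15 (methyl side) | CC[Si](CC)(CC)O[C@H](C[C@H](C)C#C)[C@@H](C(=C)[O-])CC=C.[K+] | intermediate
17 | (3S,4R,6S)-6-methyl-3-(prop-2-en-1-yl)-4-[(triethylsilyl)oxy]oct-1-en-7-yn-2-yl trifluoromethanesulfonate | CC[Si](CC)(CC)O[C@H](C[C@H](C)C#C)[C@@H](C(=C)OS(=O)(=O)C(F)(F)F)CC=C | intermediate
18 | (3S,4R,6S)-4-hydroxy-6-methyl-3-(prop-2-en-1-yl)oct-1-en-7-yn-2-yl trifluoromethanesulfonate | O[C@H](C[C@H](C)C#C)[C@@H](C(=C)OS(=O)(=O)C(F)(F)F)CC=C | intermediate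
19 | (4R,5R)-3-methylidene-5-[(2S)-2-methylbut-3-yn-1-yl]-4-(prop-2-en-1-yl)oxolan-2-one | C=C1C(=O)O[C@H](C[C@H](C)C#C)[C@@H]1CC=C | intermediate
20 | (3aR,7S,8aR)-6-ethenyl-7-methyl-3-methylidene-3,3a,4,7,8,8a-hexahydro-2H-cyclohepta[b]furan-2-one | C=C1C(=O)O[C@@H]2C[C@H](C)C(C=C)=CC[C@H]12 | intermediate
21 | 1β,5β-epoxide of 20 (oxirane across xanthanolide C1–C5, oxygen on the face of the C10 methyl; C1 keeps the vinyl group) | C=C1C(=O)O[C@@H]2C[C@H](C)[C@]3(C=C)O[C@@H]3C[C@H]12 | intermediate
22 | (4R,5R)-3-methylidene-5-[(2S)-2-methyl-3-oxobutyl]-4-(prop-2-en-1-yl)oxolan-2-one | C=C1C(=O)O[C@H](C[C@H](C)C(C)=O)[C@@H]1CC=C | intermediate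
23 | (4R,5R)-5-[(2S)-3-[(tert-butyldimethylsilyl)oxy]-2-methylbut-3-en-1-yl]-3-methylidene-4-(prop-2-en-1-yl)oxolan-2-one | C=C1C(=O)O[C@H](C[C@H](C)C(=C)O[Si](C)(C)C(C)(C)C)[C@@H]1CC=C | intermediate
24 | (3aR,7S,8aR)-6-[(tert-butyldimethylsilyl)oxy]-7-methyl-3-methylidene-3,3a,4,7,8,8a-hexahydro-2H-cyclohepta[b]furan-2-one | C=C1C(=O)O[C@@H]2C[C@H](C)C(O[Si](C)(C)C(C)(C)C)=CC[C@H]12 | intermediate
25 | (3aR,7S,8aR)-7-methyl-3-methylidenehexahydro-2H-cyclohepta[b]furan-2,6(3H)-dione | C=C1C(=O)O[C@@H]2C[C@H](C)C(=O)CC[C@H]12 | intermediate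
26 | (3S,3aR,7S,8aR)-7-methyl-3-[(phenylselanyl)methyl]hexahydro-2H-cyclohepta[b]furan-2,6(3H)-dione | c1ccccc1[Se]C[C@@H]1C(=O)O[C@@H]2C[C@H](C)C(=O)CC[C@H]12 | intermediate
27 | 2-oxopropanal (methylglyoxal) | CC(=O)C=O | starting material
28 | nitromethane | C[N+](=O)[O-] | starting material
29 | 3-hydroxy-4-nitrobutan-2-one (racemic) | CC(=O)C(O)C[N+](=O)[O-] | intermediate
30 | 1-nitro-3-oxobutan-2-yl methanesulfonate | CC(=O)C(OS(C)(=O)=O)C[N+](=O)[O-] | intermediate
31 | (3E)-4-nitrobut-3-en-2-one | CC(=O)/C=C/[N+](=O)[O-] | intermediate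
32 | lithium C1=C5 enolate of 26 | c1ccccc1[Se]C[C@@H]1C(=O)O[C@@H]2C[C@H](C)C([O-])=CC[C@H]12.[Li+] | intermediate
33 | lithium lactone enolate after C5–C13′ bond formation (C1 ketone, C11′=C12′–O−) | c1ccccc1[Se]C[C@@H]1C(=O)O[C@@H]2C[C@H](C)C(=O)[C@H](CC3=C([O-])O[C@@H]4C[C@H](C)[C@]5(C=C)O[C@@H]5C[C@H]34)C[C@H]12.[Li+] | intermediate
34 | lithium nitronate after C3–C11′ bond formation (C3 epimers) | c1ccccc1[Se]C[C@@H]1C(=O)O[C@@H]2C[C@H](C)C(=O)[C@H](C[C@]3(C(C(C)=O)C=[N+]([O-])[O-])C(=O)O[C@@H]4C[C@H](C)[C@]5(C=C)O[C@@H]5C[C@H]34)C[C@H]12.[Li+] | intermediate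
35 | lithium C1 alkoxide of the ring C nitro alcohol (C2, C3 epimers) | c1ccccc1[Se]C[C@@H]1C(=O)O[C@@H]2C[C@H](C)[C@@]3([O-])C([N+](=O)[O-])C(C(C)=O)[C@@]4(C[C@@H]3C[C@H]12)C(=O)O[C@@H]1C[C@H](C)[C@]2(C=C)O[C@@H]2C[C@@H]14.[Li+] | intermediate
36 | 13-(phenylselanyl)-11,13-dihydro derivative of 38 | c1ccccc1[Se]C[C@@H]1C(=O)O[C@@H]2C[C@H](C)[C@@]3(O)C=C(C(C)=O)[C@@]4(C[C@@H]3C[C@H]12)C(=O)O[C@@H]1C[C@H](C)[C@]2(C=C)O[C@@H]2C[C@@H]14 | intermediate
37 | selenoxide of 36 (epimers at selenium) | O=[Se](c1ccccc1)C[C@@H]1C(=O)O[C@@H]2C[C@H](C)[C@@]3(O)C=C(C(C)=O)[C@@]4(C[C@@H]3C[C@H]12)C(=O)O[C@@H]1C[C@H](C)[C@]2(C=C)O[C@@H]2C[C@@H]14 | intermediate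
38 | 4′,15′-dinor target (C1′ vinyl in place of the 3-oxobutenyl chain) | C=C1C(=O)O[C@@H]2C[C@H](C)[C@@]3(O)C=C(C(C)=O)[C@@]4(C[C@@H]3C[C@H]12)C(=O)O[C@@H]1C[C@H](C)[C@]2(C=C)O[C@@H]2C[C@@H]14 | intermediate
39 | but-3-en-2-one (methyl vinyl ketone) | CC(=O)C=C | starting material
40 | CNP0177598.1 | C=C1C(=O)O[C@@H]2C[C@H](C)[C@@]3(O)C=C(C(C)=O)[C@@]4(C[C@@H]3C[C@H]12)C(=O)O[C@@H]1C[C@H](C)[C@]2(/C=C/C(C)=O)O[C@@H]2C[C@@H]14 | target

Total step count: 23. Longest linear sequence: 18 steps (1–4, 6–12, 15–18, 21–23).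

Steps most likely to fail

Step 21. The open-chain adduct may lose nitrite before the ring closes, the lithium nitronate may add too slowly to the hindered C1 ketone, or facial selectivity at C5 and C1 may be poor. The fallback sets out from 26 and 21 and returns at 36, using only known reaction types and an acetyl group masked as a silyl-protected carbinol. Commercial (S)-2-[(tert-butyldimethylsilyl)oxy]propanal and 28 undergo a Henry reaction (Et3N cat.) to (3S)-3-[(tert-butyldimethylsilyl)oxy]-1-nitrobutan-2-ol F1, and MsCl/Et3N gives tert-butyldimethyl{[(2S,3E)-4-nitrobut-3-en-2-yl]oxy}silane F2. The enolate 32 is added to 21 as in the route, the lactone enolate 33 is trapped with F2 (tandem Michael–Michael addition), and an AcOH quench gives the open-chain nitro ketone F3, in which C3 has no acidifying carbonyl and nitrite cannot leave early. Catalytic tetramethylguanidine in MeCN closes ring C by an equilibrating nitro-aldol to the nitro cyclohexanol silyl ether F4. HF·pyridine gives the C4 alcohol F5. Parikh–Doering oxidation (SO3·pyridine, DMSO, i-Pr2NEt) gives the β-nitro ketone F6, which should lose HNO2 under the amine in the same flask to give 36.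

Step 23. Cross-metathesis may be slow or fail at the vinyl group next to the fully substituted epoxide carbon, with catalyst decomposition on the polyfunctional dimer. The fallback sets out from 19 and returns at 40, and installs the side chain at the monomer stage. Tandem ring-closing enyne metathesis and cross-metathesis of 19 with excess 39 (second-generation Grubbs catalyst, CH2Cl2, 40 °C) gives 8-epi-xanthatin F7, whose vinyl group is unhindered when it reacts. mCPBA/NaHCO3 epoxidises the γ,δ-bond to 8-epi-xanthatin 1β,5β-epoxide F8. F8 then replaces 21 in the step 21 cascade, where the enolate of 26 must add to the methylidene lactone faster than to the β-branched enone, and gives the 13-(phenylselanyl)-11,13-dihydro target F9. NaIO4 as in step 22 gives 40.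

Step 14. The peracid may attack the C1=C5 bond from the α face or with poor facial selectivity, and the vinyl epoxide may open under acid. The fallback sets out from 20 and returns at 21. N-Bromosuccinimide in aqueous THF gives the trans-bromohydrin F10 (bromonium ion on the face a peracid prefers, water at the tertiary allylic C1 from the opposite face). DBU in CH2Cl2 then closes it by intramolecular SN2 at C5, so the oxirane oxygen ends on the face opposite to that of direct epoxidation.

Further compounds
F1 | step 21 | (3S)-3-[(tert-butyldimethylsilyl)oxy]-1-nitrobutan-2-ol | C[C@H](O[Si](C)(C)C(C)(C)C)C(O)C[N+](=O)[O-]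
F2 | step 21 | tert-butyldimethyl{[(2S,3E)-4-nitrobut-3-en-2-yl]oxy}silane | C[C@H](O[Si](C)(C)C(C)(C)C)/C=C/[N+](=O)[O-]
F3 | step 21 | open-chain nitro ketone (C1 ketone; C3 bears CH2NO2 and the silyloxyethyl group) | c1ccccc1[Se]C[C@@H]1C(=O)O[C@@H]2C[C@H](C)C(=O)[C@H](C[C@]3(C(C[N+](=O)[O-])[C@H](C)O[Si](C)(C)C(C)(C)C)C(=O)O[C@@H]4C[C@H](C)[C@]5(C=C)O[C@@H]5C[C@H]34)C[C@H]12
F4 | step 21 | ring C nitro cyclohexanol silyl ether | c1ccccc1[Se]C[C@@H]1C(=O)O[C@@H]2C[C@H](C)[C@@]3(O)C([N+](=O)[O-])C([C@H](C)O[Si](C)(C)C(C)(C)C)[C@@]4(C[C@@H]3C[C@H]12)C(=O)O[C@@H]1C[C@H](C)[C@]2(C=C)O[C@@H]2C[C@@H]14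
F5 | step 21 | ring C nitro diol (free C4 alcohol) | c1ccccc1[Se]C[C@@H]1C(=O)O[C@@H]2C[C@H](C)[C@@]3(O)C([N+](=O)[O-])C([C@H](C)O)[C@@]4(C[C@@H]3C[C@H]12)C(=O)O[C@@H]1C[C@H](C)[C@]2(C=C)O[C@@H]2C[C@@H]14
F6 | step 21 | ring C β-nitro ketone | c1ccccc1[Se]C[C@@H]1C(=O)O[C@@H]2C[C@H](C)[C@@]3(O)C([N+](=O)[O-])C(C(C)=O)[C@@]4(C[C@@H]3C[C@H]12)C(=O)O[C@@H]1C[C@H](C)[C@]2(C=C)O[C@@H]2C[C@@H]14
F7 | step 23 | 8-epi-xanthatin | C=C1C(=O)O[C@@H]2C[C@H](C)C(/C=C/C(C)=O)=CC[C@H]12
F8 | step 23 | 8-epi-xanthatin 1β,5β-epoxide | C=C1C(=O)O[C@@H]2C[C@H](C)[C@]3(/C=C/C(C)=O)O[C@@H]3C[C@H]12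
F9 | step 23 | 13-(phenylselanyl)-11,13-dihydro target | c1ccccc1[Se]C[C@@H]1C(=O)O[C@@H]2C[C@H](C)[C@@]3(O)C=C(C(C)=O)[C@@]4(C[C@@H]3C[C@H]12)C(=O)O[C@@H]1C[C@H](C)[C@]2(/C=C/C(C)=O)O[C@@H]2C[C@@H]14
F10 | step 14 | trans-bromohydrin of 20 (C1 β-hydroxyl, C5 α-bromide) | C=C1C(=O)O[C@@H]2C[C@H](C)[C@@](O)(C=C)[C@@H](Br)C[C@H]12
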